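**Retrosynthetic overview**
1. The hexamer A–CH2–B–CH2–C–CH2–D–CH2–E–CH2–F (A = butyrylfilicinic acid ring, B to E = butyrylphloroglucinol rings, F = methylbutyrylphloroglucinol ring) is cut at the central C–D methylene into trimers A–B–C (27) and F–E–D (35), joined through a ring D Mannich base and its o-quinone methide.
2. Each trimer is cut at its outer methylene (A–B or F–E) and at the butyryl group of ring C or D. Both lead back to one dimer, 14: ring B (or E) with its butyryl in place, one free ring CH, and a tris(benzyloxy)benzyl arm that later becomes ring C (or D). For the A–B bond the electrophile is the ring B Mannich base 16 made from 14; for the F–E bond it is the ring F Mannich base 30, and 14 itself is the nucleophile.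
3. Feature used: in ring B the butyryl-bearing carbon lies between two C–OH carbons. The other five ring carbons (C–OH, C–CH2Ar, C–O, CH, C–OH) are C2, C3, C4, C5 and C6 of the 3-arylmethyl-4-benzyloxy-6-chloro-2-pyranone 10, and the acyl-bearing carbon is the methyl carbon of pentan-2-one, so ring B is disconnected at both ring bonds to that carbon.
4. Ring order: the pyranone ring from malonyl dichloride (steps 1 and 2), then arene ring B/E by chloride substitution, lactone opening and Claisen closure (step 6). Rings A, C, D and F are bought as phloroglucinol nuclei (17, 5, 28) and only decorated.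

Key step: step 6

Assumption: the target has no stereocentre; ring A and all phloroglucinol and pyranone intermediates are written as one tautomer each, as in the target SMILES. Rings are lettered A to F from the dimethylcyclohexadienone end.

**Route**

Step 1
Reactants: 1 malonyl dichloride (2 equiv)
Product: 2 6-chloro-4-hydroxy-2-oxo-2H-pyran-3-carbonyl chloride
Conditions: neat, 20 °C, 5 d, moisture excluded
Reagents that add atoms: none
Why: Self-condensation of the acid chloride (C-acylation of one molecule by a second, then O-acylative ring closure with loss of HCl) is the known behaviour of neat malonyl dichloride and should give the crystalline chloropyranone.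

Step 2
Reactants: 2 6-chloro-4-hydroxy-2-oxo-2H-pyran-3-carbonyl chloride
Product: 4 6-chloro-4-hydroxy-2H-pyran-2-one, via carboxylic acid 3 (not isolated)
Conditions: H2O, 1,4-dioxane, 20 → 60 °C
Reagents that add atoms: none
Why: Acyl chloride hydrolysis gives a 3-carboxy-4-hydroxypyranone (a vinylogous β-keto acid) that should decarboxylate on gentle warming, while the C6 chloride of the enolised, acidic pyranone is expected to survive acidic water.

Step 3
Reactants: 5 2,4,6-trihydroxybenzaldehyde; 6 benzyl bromide
Product: 7 2,4,6-tris(benzyloxy)benzaldehyde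
Conditions: BnBr (3.6 equiv), K2CO3, DMF, 60 °C
Reagents that add atoms: benzyl bromide 6, BrCc1ccccc1
Why: Williamson etherification of all three phenols, with the formyl group lowering the ring nucleophilicity enough to suppress C-benzylation.

Step 4
Reactants: 4 6-chloro-4-hydroxy-2H-pyran-2-one; 7 2,4,6-tris(benzyloxy)benzaldehyde
Product: 9 6-chloro-4-hydroxy-3-[2,4,6-tris(benzyloxy)benzyl]-2H-pyran-2-one, via benzylidene pyrandione 8 (not isolated)
Conditions: Hantzsch ester (diethyl 2,6-dimethyl-1,4-dihydropyridine-3,5-dicarboxylate, 1.1 equiv), L-proline (20 mol%), CH2Cl2, 25 °C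
Reagents that add atoms: none
Why: Knoevenagel condensation at C3 (the carbon between the two carbonyl-type carbons) followed by conjugate hydride transfer from the Hantzsch ester is the established three-component reductive alkylation of 4-hydroxy-2-pyranones, and the doubly ortho-substituted arylidene cannot take up a second pyranone.

Step 5
Reactants: 9 6-chloro-4-hydroxy-3-[2,4,6-tris(benzyloxy)benzyl]-2H-pyran-2-one
Product: 10 4-(benzyloxy)-6-chloro-3-[2,4,6-tris(benzyloxy)benzyl]-2H-pyran-2-one
Conditions: BnOH, PPh3, diisopropyl azodicarboxylate, THF, 0 → 25 °C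
Reagents that add atoms: benzyl alcohol, OCc1ccccc1
Why: Mitsunobu etherification uses the acidic 4-OH as pronucleophile and should alkylate O4 to the 4-alkoxy-2-pyranone without any base that could touch the C6 chloride.

Step 6
Reactants: 10 4-(benzyloxy)-6-chloro-3-[2,4,6-tris(benzyloxy)benzyl]-2H-pyran-2-one; 11 pentan-2-one
Product: 14 1-{4-(benzyloxy)-2,6-dihydroxy-3-[2,4,6-tris(benzyloxy)benzyl]phenyl}butan-1-one, via 6-(2-oxopentyl)pyranone 12 (not isolated), via ring-opened benzyl ester 13 (not isolated)
Conditions: 11 (2.4 equiv), LiN(iPr)2 (2.3 equiv), THF, −78 °C; then 10, −78 → 0 °C; then NaOCH2Ph (3 equiv, 1 M in BnOH), 0 → 60 °C; aq. HCl work-up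
Reagents that add atoms: pentan-2-one 11, CCCC(C)=O
Why: Proposed new method: the kinetic lithium enolate of 11, formed at the methyl carbon by LiN(iPr)2 at −78 °C, should add at C6 of 10 (the δ-carbon of a doubly vinylogous acyl chloride) and expel chloride, an addition–elimination whose closest known relatives are the attack of ketone carbanions at C6 in 2-pyranone-to-arene ring transformations and substitutions of β-chloro enones, and the second equivalent of enolate deprotonates the new, doubly activated CH2 of 12. Sodium benzyloxide then opens the lactone at C2 to benzyl ester 13, in which the double bond inherited from the ring holds the ester cis to the 5,7-dioxo chain, and C6 of that chain (the former methyl carbon of 11) attacks the ester carbon in a 6-exo-trig Claisen condensation that closes ring B; loss of benzyloxide and enolisation give the arene, as in the known alkoxide-mediated Claisen recyclisation of 6-(2-oxoalkyl)-4-alkoxy-2-pyranones to acylphloroglucinols. The step needs attack at C6 and not at the lactone carbonyl or C4, which the chloride leaving group at C6 and the bulky arylmethyl group at C3 (flanking C2 and C4) should secure, and Claisen instead of aldol closure, which follows because C3 is fully substituted and O4 is a benzyl ether, so no nucleophilic carbon sits next to the ester. Benzyloxide is used as the ring-opening alkoxide so that any alkoxy exchange at C4 is degenerate, the O4 benzyl ether prevents an oxyanion that would switch off the pyranone, and no stereocentre is formed.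

Step 7
Reactants: 14 1-{4-(benzyloxy)-2,6-dihydroxy-3-[2,4,6-tris(benzyloxy)benzyl]phenyl}butan-1-one; 15 bis(dimethylamino)methane
Product: 16 1-{4-(benzyloxy)-3-[(dimethylamino)methyl]-2,6-dihydroxy-5-[2,4,6-tris(benzyloxy)benzyl]phenyl}butan-1-one
Conditions: Me2NCH2NMe2 (1.2 equiv), 1,4-dioxane, 50 °C
Reagents that add atoms: bis(dimethylamino)methane 15, CN(C)CN(C)C
Why: Phenolic Mannich reaction in which the acidic acylphloroglucinol OH protonates the aminal and the iminium ion attacks the only free carbon of ring B (ortho and para to OH), while the fully etherified arm ring does not react without acid.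

Step 8
Reactants: 17 phloroglucinol; 18 butanoyl chloride
Product: 19 1-(2,4,6-trihydroxyphenyl)butan-1-one
Conditions: PrCOCl, AlCl3, PhNO2–CH2Cl2, 0 → 40 °C; aq. HCl
Reagents that add atoms: butanoyl chloride 18, CCCC(Cl)=O
Why: Friedel–Crafts acylation of phloroglucinol stops at the monoketone because the first acyl group deactivates the ring.

Step 9
Reactants: 19 1-(2,4,6-trihydroxyphenyl)butan-1-one; 20 iodomethane
Product: 21 2-butanoyl-3,5-dihydroxy-4,4-dimethylcyclohexa-2,5-dien-1-one (butyrylfilicinic acid)
Conditions: MeI (2.2 equiv), NaOCH3, MeOH, 0 → 25 °C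
Reagents that add atoms: iodomethane 20, CI
Why: Base-mediated double C-methylation of the acylphloroglucinol at one ring carbon (enolate alkylation with dearomatisation) is the classical entry to acylfilicinic acids, and the under- and over-methylated companions should be separable.

Step 10
Reactants: 16 ring B Mannich base of the dimer; 21 butyrylfilicinic acid (1.5 equiv)
Product: 23 benzyl-protected ring A–B–C trimer (ring C still without butyryl), via o-quinone methide 22 (not isolated)
Conditions: 1,4-dioxane, 90 °C, N2 sweep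
Reagents that add atoms: none
Why: Thermal loss of dimethylamine from the Mannich base should give o-quinone methide 22, which is trapped by Michael addition of C6 of 21 (the carbon between its two enolised carbonyls) with rearomatisation of ring B, the standard use of phenolic Mannich bases as benzylating agents.

Step 11
Reactants: 23 benzyl-protected ring A–B–C trimer
Product: 24 ring A–B–C trimer with free phloroglucinol ring C (no butyryl on ring C)
Conditions: H2 (1 atm), Pd/C (10% palladium on carbon), EtOAc–MeOH, 25 °C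
Reagents that add atoms: none
Why: Hydrogenolysis of the four benzyl aryl ethers, under neutral conditions that should leave the chelated aryl ketones, the enolised triketone of ring A and the diarylmethane bridges untouched.

Step 12
Reactants: 24 ring A–B–C trimer with free ring C; 25 butanenitrile
Product: 27 ring A–B–C trimer with one free CH on ring C, via ketiminium chloride 26 (not isolated)
Conditions: PrCN, ZnCl2, HCl (g), Et2O–1,4-dioxane, 0 °C; then H2O, 80 °C
Reagents that add atoms: butanenitrile 25, CCCC#N; water, O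
Why: Houben–Hoesch acylation should attack only ring C, the one phloroglucinol ring without an acyl group (its two free carbons are equivalent), and the ketiminium salt blocks a second acylation before it is hydrolysed to the ketone.

Step 13
Reactants: 28 2-methylbenzene-1,3,5-triol; 18 butanoyl chloride
Product: 29 1-(2,4,6-trihydroxy-3-methylphenyl)butan-1-one
Conditions: PrCOCl, AlCl3, PhNO2–CH2Cl2, 0 → 40 °C; aq. HCl
Reagents that add atoms: butanoyl chloride 18, CCCC(Cl)=O
Why: Friedel–Crafts monoacylation at one of the two equivalent free carbons of methylphloroglucinol.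

Step 14
Reactants: 29 1-(2,4,6-trihydroxy-3-methylphenyl)butan-1-one; 15 bis(dimethylamino)methane
Product: 30 1-{3-[(dimethylamino)methyl]-2,4,6-trihydroxy-5-methylphenyl}butan-1-one
Conditions: Me2NCH2NMe2 (1.1 equiv), 1,4-dioxane, 25 → 50 °C
Reagents that add atoms: bis(dimethylamino)methane 15, CN(C)CN(C)C
Why: Phenolic Mannich reaction at the single free ring carbon of 29 (ortho and para to hydroxyl groups), the acidic acylphloroglucinol OH activating the aminal without added acid.

Step 15
Reactants: 30 ring F Mannich base (1.3 equiv); 14 1-{4-(benzyloxy)-2,6-dihydroxy-3-[2,4,6-tris(benzyloxy)benzyl]phenyl}butan-1-one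
Product: 32 benzyl-protected ring F–E–D trimer (ring D still without butyryl), via ring F o-quinone methide 31 (not isolated)
Conditions: 1,4-dioxane, 90 °C, N2 sweep
Reagents that add atoms: none
Why: Thermal loss of dimethylamine from 30 should give the ring F o-quinone methide 31, which cannot be C-alkylated by its own fully substituted precursor and is trapped by Michael-type addition of the one phenolic free carbon of 14 (ortho and para to OH), the benzyl-etherified arm ring being a far weaker nucleophile without acid; rearomatisation forms the F–E methylene and makes the arene ring of 14 into ring E.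

Step 16
Reactants: 32 benzyl-protected ring F–E–D trimer
Product: 33 ring F–E–D trimer with free phloroglucinol ring D (no butyryl on ring D)
Conditions: H2 (1 atm), Pd/C (10% palladium on carbon), EtOAc–MeOH, 25 °C
Reagents that add atoms: none
Why: Hydrogenolysis of the four benzyl ethers under neutral conditions, as in step 11.

Step 17
Reactants: 33 ring F–E–D trimer with free ring D; 25 butanenitrile
Product: 35 ring F–E–D trimer with one free CH on ring D, via ketiminium chloride 34 (not isolated)
Conditions: PrCN, ZnCl2, HCl (g), Et2O–1,4-dioxane, 0 °C; then H2O, 80 °C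
Reagents that add atoms: butanenitrile 25, CCCC#N; water, O
Why: Houben–Hoesch acylation of the only non-acylated ring (ring D), self-limiting at the monoketone as in step 12.

Step 18
Reactants: 35 ring F–E–D trimer; 15 bis(dimethylamino)methane
Product: 36 ring D Mannich base of the F–E–D trimer
Conditions: Me2NCH2NMe2 (1.1 equiv), 1,4-dioxane, 25 °C
Reagents that add atoms: bis(dimethylamino)methane 15, CN(C)CN(C)C
Why: Phenolic Mannich reaction at the single remaining aromatic CH of 35, on ring D.

Step 19
Reactants: 36 ring D Mannich base; 27 ring A–B–C trimer (1.2 equiv)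
Product: 38 target hexamer CNP0309827.0, via o-quinone methide 37 (not isolated)
Conditions: 1,4-dioxane, 70 °C, N2 sweep
Reagents that add atoms: none
Why: Elimination of dimethylamine from 36 should give the ring D o-quinone methide 37, and 27 offers one nucleophilic ring carbon only (the free CH of ring C; ring A is fully substituted), so Michael-type C-alkylation forms the C–D methylene and completes the chain.

**Compound list**
1 | malonyl dichloride | O=C(Cl)CC(Cl)=O | starting material
2 | 6-chloro-4-hydroxy-2-oxo-2H-pyran-3-carbonyl chloride | O=C(Cl)C1=C(O)C=C(Cl)OC1=O | intermediate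
3 | 6-chloro-4-hydroxy-2-oxo-2H-pyran-3-carboxylic acid (not isolated, step 2) | OC(=O)C1=C(O)C=C(Cl)OC1=O | intermediate
4 | 6-chloro-4-hydroxy-2H-pyran-2-one | O=C1C=C(O)C=C(Cl)O1 | intermediate
5 | 2,4,6-trihydroxybenzaldehyde | O=Cc1c(O)cc(O)cc1O | starting material
6 | benzyl bromide | BrCc1ccccc1 | starting material
7 | 2,4,6-tris(benzyloxy)benzaldehyde | O=Cc1c(OCc2ccccc2)cc(OCc3ccccc3)cc1OCc4ccccc4 | intermediate
8 | 6-chloro-3-[2,4,6-tris(benzyloxy)benzylidene]-2H-pyran-2,4(3H)-dione (not isolated, step 4; alkene geometry not defined, both isomers are reduced to 9) | O=C1OC(Cl)=CC(=O)C1=Cc2c(OCc3ccccc3)cc(OCc4ccccc4)cc2OCc5ccccc5 | intermediate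
9 | 6-chloro-4-hydroxy-3-[2,4,6-tris(benzyloxy)benzyl]-2H-pyran-2-one | O=C1OC(Cl)=CC(O)=C1Cc2c(OCc3ccccc3)cc(OCc4ccccc4)cc2OCc5ccccc5 | intermediate
10 | 4-(benzyloxy)-6-chloro-3-[2,4,6-tris(benzyloxy)benzyl]-2H-pyran-2-one (key-step precursor) | O=C1OC(Cl)=CC(OCc2ccccc2)=C1Cc3c(OCc4ccccc4)cc(OCc5ccccc5)cc3OCc6ccccc6 | intermediate
11 | pentan-2-one | CCCC(C)=O | starting material
12 | 4-(benzyloxy)-6-(2-oxopentyl)-3-[2,4,6-tris(benzyloxy)benzyl]-2H-pyran-2-one (not isolated, step 6) | CCCC(=O)CC1=CC(OCc2ccccc2)=C(Cc3c(OCc4ccccc4)cc(OCc5ccccc5)cc3OCc6ccccc6)C(=O)O1 | intermediate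
13 | benzyl (2E)-3-(benzyloxy)-5,7-dioxo-2-[2,4,6-tris(benzyloxy)benzyl]dec-2-enoate (not isolated, step 6) | CCCC(=O)CC(=O)C/C(OCc1ccccc1)=C(/Cc2c(OCc3ccccc3)cc(OCc4ccccc4)cc2OCc5ccccc5)C(=O)OCc6ccccc6 | intermediate
14 | 1-{4-(benzyloxy)-2,6-dihydroxy-3-[2,4,6-tris(benzyloxy)benzyl]phenyl}butan-1-one (key-step product; ring B or E with the protected arm) | CCCC(=O)c1c(O)cc(OCc2ccccc2)c(Cc3c(OCc4ccccc4)cc(OCc5ccccc5)cc3OCc6ccccc6)c1O | intermediate
15 | bis(dimethylamino)methane | CN(C)CN(C)C | starting material
16 | 1-{4-(benzyloxy)-3-[(dimethylamino)methyl]-2,6-dihydroxy-5-[2,4,6-tris(benzyloxy)benzyl]phenyl}butan-1-one | CCCC(=O)c1c(O)c(CN(C)C)c(OCc2ccccc2)c(Cc3c(OCc4ccccc4)cc(OCc5ccccc5)cc3OCc6ccccc6)c1O | intermediate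
17 | phloroglucinol (benzene-1,3,5-triol) | Oc1cc(O)cc(O)c1 | starting material
18 | butanoyl chloride | CCCC(Cl)=O | starting material
19 | 1-(2,4,6-trihydroxyphenyl)butan-1-one | CCCC(=O)c1c(O)cc(O)cc1O | intermediate
20 | iodomethane | CI | starting material
21 | 2-butanoyl-3,5-dihydroxy-4,4-dimethylcyclohexa-2,5-dien-1-one (butyrylfilicinic acid) | CCCC(=O)C1=C(O)C(C)(C)C(O)=CC1=O | intermediate
22 | 5-(benzyloxy)-2-butanoyl-3-hydroxy-6-methylidene-4-[2,4,6-tris(benzyloxy)benzyl]cyclohexa-2,4-dien-1-one (ring B o-quinone methide, not isolated, step 10) | CCCC(=O)C1=C(O)C(Cc2c(OCc3ccccc3)cc(OCc4ccccc4)cc2OCc5ccccc5)=C(OCc6ccccc6)C(=C)C1=O | intermediate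
23 | 2-butanoyl-6-({6-(benzyloxy)-3-butanoyl-2,4-dihydroxy-5-[2,4,6-tris(benzyloxy)benzyl]phenyl}methyl)-3,5-dihydroxy-4,4-dimethylcyclohexa-2,5-dien-1-one | CCCC(=O)C1=C(O)C(C)(C)C(O)=C(Cc2c(O)c(C(=O)CCC)c(O)c(Cc3c(OCc4ccccc4)cc(OCc5ccccc5)cc3OCc6ccccc6)c2OCc7ccccc7)C1=O | intermediate
24 | 2-butanoyl-6-{[3-butanoyl-2,4,6-trihydroxy-5-(2,4,6-trihydroxybenzyl)phenyl]methyl}-3,5-dihydroxy-4,4-dimethylcyclohexa-2,5-dien-1-one | CCCC(=O)C1=C(O)C(C)(C)C(O)=C(Cc2c(O)c(C(=O)CCC)c(O)c(Cc3c(O)cc(O)cc3O)c2O)C1=O | intermediate
25 | butanenitrile | CCCC#N | starting material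
26 | ketiminium chloride of 27 (ring C carries C(=NH2+)Pr in place of butanoyl; not isolated, step 12) | CCCC(=O)C1=C(O)C(C)(C)C(O)=C(Cc2c(O)c(C(=O)CCC)c(O)c(Cc3c(O)cc(O)c(C(=[NH2+])CCC)c3O)c2O)C1=O.[Cl-] | intermediate
27 | 2-butanoyl-6-{[3-butanoyl-5-(3-butanoyl-2,4,6-trihydroxybenzyl)-2,4,6-trihydroxyphenyl]methyl}-3,5-dihydroxy-4,4-dimethylcyclohexa-2,5-dien-1-one (ring A–B–C trimer) | CCCC(=O)C1=C(O)C(C)(C)C(O)=C(Cc2c(O)c(C(=O)CCC)c(O)c(Cc3c(O)cc(O)c(C(=O)CCC)c3O)c2O)C1=O | intermediate
28 | 2-methylbenzene-1,3,5-triol | Cc1c(O)cc(O)cc1O | starting material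
29 | 1-(2,4,6-trihydroxy-3-methylphenyl)butan-1-one | CCCC(=O)c1c(O)cc(O)c(C)c1O | intermediate
30 | 1-{3-[(dimethylamino)methyl]-2,4,6-trihydroxy-5-methylphenyl}butan-1-one (ring F Mannich base) | CCCC(=O)c1c(O)c(C)c(O)c(CN(C)C)c1O | intermediate
31 | 2-butanoyl-3,5-dihydroxy-4-methyl-6-methylidenecyclohexa-2,4-dien-1-one (ring F o-quinone methide, not isolated, step 15) | CCCC(=O)C1=C(O)C(C)=C(O)C(=C)C1=O | intermediate
32 | 1-{3-[(6-(benzyloxy)-3-butanoyl-2,4-dihydroxy-5-[2,4,6-tris(benzyloxy)benzyl]phenyl)methyl]-2,4,6-trihydroxy-5-methylphenyl}butan-1-one | CCCC(=O)c1c(O)c(C)c(O)c(Cc2c(O)c(C(=O)CCC)c(O)c(Cc3c(OCc4ccccc4)cc(OCc5ccccc5)cc3OCc6ccccc6)c2OCc7ccccc7)c1O | intermediate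
33 | 1-{3-[3-butanoyl-2,4,6-trihydroxy-5-(2,4,6-trihydroxybenzyl)benzyl]-2,4,6-trihydroxy-5-methylphenyl}butan-1-one | CCCC(=O)c1c(O)c(C)c(O)c(Cc2c(O)c(C(=O)CCC)c(O)c(Cc3c(O)cc(O)cc3O)c2O)c1O | intermediate
34 | ketiminium chloride of 35 (ring D carries C(=NH2+)Pr in place of butanoyl; not isolated, step 17) | CCCC(=O)c1c(O)c(C)c(O)c(Cc2c(O)c(C(=O)CCC)c(O)c(Cc3c(O)cc(O)c(C(=[NH2+])CCC)c3O)c2O)c1O.[Cl-] | intermediate
35 | 1-{3-[3-butanoyl-5-(3-butanoyl-2,4,6-trihydroxybenzyl)-2,4,6-trihydroxybenzyl]-2,4,6-trihydroxy-5-methylphenyl}butan-1-one (ring F–E–D trimer) | CCCC(=O)c1c(O)c(C)c(O)c(Cc2c(O)c(C(=O)CCC)c(O)c(Cc3c(O)cc(O)c(C(=O)CCC)c3O)c2O)c1O | intermediate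
36 | 1-{3-[3-butanoyl-5-{3-butanoyl-5-[(dimethylamino)methyl]-2,4,6-trihydroxybenzyl}-2,4,6-trihydroxybenzyl]-2,4,6-trihydroxy-5-methylphenyl}butan-1-one | CCCC(=O)c1c(O)c(C)c(O)c(Cc2c(O)c(C(=O)CCC)c(O)c(Cc3c(O)c(CN(C)C)c(O)c(C(=O)CCC)c3O)c2O)c1O | intermediate
37 | ring D o-quinone methide of the F–E–D trimer (ring D = 2-butanoyl-3,5-dihydroxy-6-methylidenecyclohexa-2,4-dien-1-one bearing the ring E benzyl group at C4; not isolated, step 19) | CCCC(=O)c1c(O)c(C)c(O)c(Cc2c(O)c(C(=O)CCC)c(O)c(CC3=C(O)C(=C)C(=O)C(C(=O)CCC)=C3O)c2O)c1O | intermediate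
38 | CNP0309827.0, the methylene-linked hexamer A–B–C–D–E–F | CCCC(=O)C1=C(O)C(C)(C)C(O)=C(Cc2c(O)c(Cc3c(O)c(Cc4c(O)c(Cc5c(O)c(Cc6c(O)c(C)c(O)c(C(=O)CCC)c6O)c(O)c(C(=O)CCC)c5O)c(O)c(C(=O)CCC)c4O)c(O)c(C(=O)CCC)c3O)c(O)c(C(=O)CCC)c2O)C1=O | target

**Step count**
Total: 19 steps. Longest linear sequence: 10 steps (1, 2, 4, 5, 6, 15, 16, 17, 18, 19; the path 1, 2, 4, 5, 6, 7, 10, 11, 12, 19 is equally long). Step 6 is run once and its product 14 feeds both trimers: through Mannich base 16 for A–B–C, and directly as the nucleophile of step 15 for F–E–D.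

**Steps most likely to fail**

Step 6 (proposed new method). The enolate may attack the lactone carbonyl instead of C6, the kinetic enolate may equilibrate before it is consumed, or the anionic pyranone may open too slowly for closure to start. The fallback uses known chemistry, sets out from aldehyde 7 and returns at 14. Commercial 4-hydroxy-6-methyl-2H-pyran-2-one is reductively alkylated with 7 (Hantzsch ester, L-proline, as in step 4) to 4-hydroxy-6-methyl-3-[2,4,6-tris(benzyloxy)benzyl]-2H-pyran-2-one F1. Mitsunobu benzylation (BnOH, PPh3, diisopropyl azodicarboxylate) gives 4-(benzyloxy)-6-methyl-3-[2,4,6-tris(benzyloxy)benzyl]-2H-pyran-2-one F2. Lateral lithiation of the 6-methyl group with LiN(iPr)2 (2 equiv, THF, −78 °C) and C-acylation with methyl butanoate delivers 12 as an isolated compound, which is recyclised with NaOCH2Ph in benzyl alcohol to 14. The acyl-bearing ring carbon is then the 6-methyl carbon of the pyranone, ring B still closes by the same lactone-opening Claisen condensation, and both operations are established for 4-alkoxy-6-methyl-2-pyranones.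

Step 19. Heat and liberated amine may cause retro-Michael cleavage of methylene bridges already in place, which scrambles the ring order, and the quinone methide may be consumed by self-condensation before 27 traps it. The fallback sets out from 36 and returns at 38. Quaternisation with iodomethane in THF gives the ring D trimethylammonium iodide of the F–E–D trimer F3. From this salt the quinone methide is released at 0 to 20 °C with NaHCO3 in aqueous acetonitrile in the presence of 27, so the C–D bond forms without heating and without free secondary amine.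

Step 12 (the same operation recurs in step 17). HCl/ZnCl2 and the hot aqueous hydrolysis may cleave or shift methylene bridges, and the polyphenol may be poorly soluble, leaving the ketiminium salt unhydrolysed. The fallback sets out from 24 and returns at 27. Vilsmeier–Haack acylation with the chloroiminium salt made from N,N-dimethylbutanamide and POCl3 (MeCN, 0 to 25 °C) gives the ring C N,N-dimethyliminium chloride of the A–B–C trimer F4, which is hydrolysed with aqueous sodium acetate at 40 °C to 27. This avoids gaseous HCl and boiling acid.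

**Further compounds**
F1 | step 6 | 4-hydroxy-6-methyl-3-[2,4,6-tris(benzyloxy)benzyl]-2H-pyran-2-one | CC1=CC(O)=C(Cc2c(OCc3ccccc3)cc(OCc4ccccc4)cc2OCc5ccccc5)C(=O)O1
F2 | step 6 | 4-(benzyloxy)-6-methyl-3-[2,4,6-tris(benzyloxy)benzyl]-2H-pyran-2-one | CC1=CC(OCc2ccccc2)=C(Cc3c(OCc4ccccc4)cc(OCc5ccccc5)cc3OCc6ccccc6)C(=O)O1
F3 | step 19 | ring D trimethylammonium iodide of the F–E–D trimer | CCCC(=O)c1c(O)c(C)c(O)c(Cc2c(O)c(C(=O)CCC)c(O)c(Cc3c(O)c(C[N+](C)(C)C)c(O)c(C(=O)CCC)c3O)c2O)c1O.[I-]
F4 | step 12 | ring C N,N-dimethyliminium chloride of the A–B–C trimer | CCCC(=O)C1=C(O)C(C)(C)C(O)=C(Cc2c(O)c(C(=O)CCC)c(O)c(Cc3c(O)cc(O)c(C(CCC)=[N+](C)C)c3O)c2O)C1=O.[Cl-]
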